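**Retrosynthetic overview**

1. Numbering used throughout: C1 lactone carbonyl, C2 (CH–CH3), C3 (CH–OAc), C4 (quaternary C–CH3), C5 (ring-fusion CH–O of the lactone), C6 (CH–CH3), C7 (CH–O-acyl), C8 (CH(CH3)–O). Last disconnections: the Z-enone comes from semi-hydrogenation of a 4-oxodec-2-ynoate ester on O7, and C2 from hydrogenation of a 2-methylene lactone.
2. Key disconnection, the C3–C4 bond: the lactone ring (O5–C1–C2–C3–C4–C5) is closed by intramolecular Hosomi–Sakurai-type addition of a (Z)-3-acetoxy-2-(silylmethyl)acrylate, esterified on O5, to the C4 methyl ketone. The new C4 oxygen then closes the oxane ring on the C8 methyl ketone, and the ketal is reduced in the same flask.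
3. Enabling feature: around the oxane oxygen the carbons C4–C5–C6–C7–C8 form a Cs-pseudosymmetric CH3/O/CH3/O/CH3 array, broken only by C3 on C4. C4 and C8 are therefore the two carbonyls of one all-syn, pseudo-meso 3,5-dioxy-4-methylheptane-2,6-dione, and the C4 oxygen formed in the C–C step sits 1,5 to the C8 ketone.
4. The heptanedione comes from one Evans syn aldol (propanoyl oxazolidinone + methacrolein), an isopropenyl ketone, a chelation-controlled reduction and a double ozonolysis.
5. Ring order: lactone ring first (C3–C4), oxane ring second (C4–O–C8), both in step 12. Two side branches supply acid 14 (from 3-(trimethylsilyl)propanoic acid) and acid 26 (from heptanal).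

Key step: step 12

Remark: the side-chain carbinol (C4′ of 24–28) is carried as the racemate because it is oxidized to the ketone in step 19, so 27 and 28 are C4′ epimer pairs.

**Route**

Step 1
Reactants: 1 (4R)-4-benzyl-3-propanoyl-1,3-oxazolidin-2-one; 2 methacrolein
Product: 3 (4R)-4-benzyl-3-[(2R,3R)-3-hydroxy-2,4-dimethylpent-4-enoyl]-1,3-oxazolidin-2-one
Conditions: Bu2BOTf, i-Pr2NEt, CH2Cl2, −78 to 0 °C; then MeOH, pH 7 buffer, H2O2
Reagents that add atoms: none
Why: Evans syn aldol reaction, in which the Z-boron enolate of the (R)-auxiliary adds to methacrolein through a Zimmerman–Traxler chair and sets C6 and C7 as the 2R,3R syn pair.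

Step 2
Reactants: 3 (aldol adduct)
Product: 4 (2R,3R)-3-hydroxy-N-methoxy-N,2,4-trimethylpent-4-enamide
Conditions: MeNH(OMe)·HCl, AlMe3, CH2Cl2, −20 to 0 °C; 0.5 M HCl work-up
Reagents that add atoms: N,O-dimethylhydroxylamine hydrochloride, CNOC.Cl
Why: Aluminium amide transamidation of the imide to the Weinreb amide, assisted by the free β-hydroxyl, should release the auxiliary without touching the stereocentres.

Step 3
Reactants: 4 (hydroxy Weinreb amide)
Product: 5 (2R,3R)-3-(benzyloxy)-N-methoxy-N,2,4-trimethylpent-4-enamide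
Conditions: BnOC(=NH)CCl3, TfOH (5 mol %), CH2Cl2–cyclohexane, 0 °C
Reagents that add atoms: benzyl 2,2,2-trichloroacetimidate, ClC(Cl)(Cl)C(=N)OCc1ccccc1
Why: Acid-catalysed imidate benzylation avoids the retro-aldol cleavage that basic benzylation of a β-hydroxy amide would cause, and the benzyl ether later serves as the chelating group.

Step 4
Reactants: 5 (benzyloxy Weinreb amide); 6 isopropenylmagnesium bromide
Product: 7 (4R,5R)-5-(benzyloxy)-2,4,6-trimethylhepta-1,6-dien-3-one
Conditions: THF, 0 °C; aqueous NH4Cl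
Reagents that add atoms: none
Why: Weinreb ketone synthesis, in which the chelated tetrahedral intermediate prevents over-addition and releases the enone only on work-up.

Step 5
Reactants: 7 (enone)
Product: 8 (3S,4S,5R)-5-(benzyloxy)-2,4,6-trimethylhepta-1,6-dien-3-ol
Conditions: Zn(BH4)2, Et2O, −30 °C; aqueous NH4Cl
Reagents that add atoms: none
Why: Chelation-controlled 1,2-reduction, in which zinc bridges the ketone and the β-benzyloxy oxygen and hydride adds to the half-chair chelate anti to the α-methyl group, should give the 3,5-syn and 3,4-syn alcohol (the all-syn C5–C6–C7 triad).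

Step 6
Reactants: 8 (diene alcohol)
Product: 9 (3S,4S,5R)-5-(benzyloxy)-3-hydroxy-4-methylheptane-2,6-dione
Conditions: O3, CH2Cl2–MeOH, −78 °C; then Me2S, −78 °C to rt
Reagents that add atoms: ozone, [O-][O+]=O
Why: Ozonolysis with reductive work-up cleaves both 1,1-disubstituted alkenes to the C4 and C8 methyl ketones in one operation, leaving the benzyl ether and the stereocentres untouched at −78 °C.

Step 7
Reactants: 10 3-(trimethylsilyl)propanoic acid
Product: 11 prop-2-en-1-yl 3-(trimethylsilyl)propanoate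
Conditions: allyl bromide, K2CO3, DMF, rt
Reagents that add atoms: allyl bromide, C=CCBr
Why: Carboxylate O-alkylation gives an ester that can later be cleaved under neutral conditions.

Step 8
Reactants: 11 (allyl ester)
Product: 12 prop-2-en-1-yl 2-formyl-3-(trimethylsilyl)propanoate (racemic, mainly the hydroxymethylene enol)
Conditions: LiN(i-Pr)2, THF, −78 °C; HCO2Et, −78 °C; cold 1 M HCl
Reagents that add atoms: ethyl formate, CCOC=O
Why: Crossed Claisen formylation of the ester enolate, run at −78 °C where the allyl ester enolate does not undergo Ireland–Claisen rearrangement, installs C3 at the aldehyde oxidation level.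

Step 9
Reactants: 12 (formyl ester)
Product: 13 prop-2-en-1-yl (2Z)-3-(acetyloxy)-2-[(trimethylsilyl)methyl]prop-2-enoate
Conditions: Ac2O, Et3N, DMAP (10 mol %), CH2Cl2, 0 °C to rt
Reagents that add atoms: acetic anhydride, CC(=O)OC(C)=O
Why: O-acetylation of the hydroxymethylene ester, where reversible acetyl transfer under DMAP should let the enol acetate settle as the more stable isomer with the acetoxy group trans to the ester (Z by the sequence rule), to be purified and assigned by NOE at this stage.

Step 10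
Reactants: 13 (allyl enol acetate)
Product: 14 (2Z)-3-(acetyloxy)-2-[(trimethylsilyl)methyl]prop-2-enoic acid
Conditions: Pd(PPh3)4 (5 mol %), HCO2H, Et3N, THF, rt
Reagents that add atoms: none
Why: Tsuji–Trost deallylation with formate as hydride donor frees the acid under neutral conditions that should leave the enol acetate and the allylsilane intact.

Step 11
Reactants: 14 (acid); 9 (hydroxy diketone)
Product: 16 (3S,4R,5R)-5-(benzyloxy)-4-methyl-2,6-dioxoheptan-3-yl (2Z)-3-(acetyloxy)-2-[(trimethylsilyl)methyl]prop-2-enoate, via acid chloride 15 (not isolated)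
Conditions: 14, 1-chloro-N,N,2-trimethylprop-1-en-1-amine, CH2Cl2, 0 °C; then 9, pyridine, −20 to 0 °C
Reagents that add atoms: none
Why: Neutral acid chloride formation followed by acylation of the open-chain secondary hydroxyl with pyridine as the only base, with no DMAP so that the activated enol acetate does not transfer its acetyl group.

Step 12
Reactants: 16 (diketone allylsilane ester)
Product: 19 (4S,4aS,6S,7R,8R,8aS)-7-(benzyloxy)-4a,6,8-trimethyl-3-methylidene-2-oxooctahydropyrano[3,2-b]pyran-4-yl acetate, via C4 silyl ether lactone 17 (not isolated), via bicyclic C8 silyl ketal 18 (not isolated)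
Conditions: Me3SiOTf (0.3 equiv), 2,6-di-tert-butyl-4-methylpyridine (0.1 equiv), CH2Cl2, −78 to −30 °C; then Et3SiH (3 equiv), −78 to 0 °C
Reagents that add atoms: none
Why: Proposed new method: Me3SiOTf silylates the C4 ketone oxygen and the tethered allylsilane adds through its γ-carbon C3 in an open, anti-SE2′ transition state, after which the β-silyl cation loses Me3Si+ to leave the 2-methylene group and regenerate the promoter; the closest known reaction type is the Lewis-acid-mediated Hosomi–Sakurai addition of 2-(trimethylsilylmethyl)acrylates to carbonyl compounds, including its intramolecular use for α-methylene lactones, and what is new is the γ-acetoxy substituent, the ketone acceptor and the ester-linked six-membered ring. The lactone ring closes by this C3–C4 bond in a 6-exo-trig mode at the carbonyl through the s-cis ester rotamer (the rotamer that ring-closing metathesis of acrylates to dihydropyranones also uses), and the oxane ring then closes by 6-exo-trig addition of the C4 silyl ether oxygen to the silyl-activated C8 ketone, ionization of the silyl ketal and hydride transfer from Et3SiH. C4 should be set by a chair-like Cornforth arrangement with the silylated carbonyl oxygen antiperiplanar to the C5–O bond and equatorial, the C4 methyl axial and the C5 side chain equatorial; C3 by the Z geometry of the enol acetate, whose acetoxy group is trans to C1 and therefore ends equatorial; and C8 by axial hydride delivery to the cyclic oxocarbenium ion, which puts the C8 methyl equatorial. The step needs bonding through C3 and not C2, which the β-silyl effect, the weak donor ability of an acyloxy group and the fact that bonding at C2 would join two fully substituted carbons should secure, and reaction at the C4 and not the C8 ketone, which ring size secures (six-membered against ten-membered). A monodentate silyl Lewis acid is chosen because a closed, metal-bridged transition state would force the C4 oxygen axial and give the C4 epimer.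

Step 13
Reactants: 19 (methylene lactone)
Product: 21 (3R,4S,4aS,6S,7R,8R,8aS)-7-hydroxy-3,4a,6,8-tetramethyl-2-oxooctahydropyrano[3,2-b]pyran-4-yl acetate, via saturated 7-O-benzyl lactone 20 (not isolated)
Conditions: H2 (1 atm), RhCl(PPh3)3 (10 mol %), EtOAc–EtOH, rt; then silica plug, Pd on carbon, H2 (1 atm), rt
Reagents that add atoms: none
Why: Homogeneous hydrogenation of the 1,1-disubstituted alkene from the face opposite the axial C4 methyl and the C3 acetate should set C2 with its methyl cis to both, and because the acetate is then no longer allylic the following Pd-catalysed hydrogenolysis of the benzyl ether cannot cleave it.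

Step 14
Reactants: 22 heptanal; 23 ethynylmagnesium bromide
Product: 24 non-1-yn-3-ol (racemic)
Conditions: THF, 0 °C; aqueous NH4Cl
Reagents that add atoms: none
Why: Grignard addition of the acetylide to the aldehyde gives the carbinol, whose configuration is irrelevant because it is oxidized later.

Step 15
Reactants: 24 (alkynol)
Product: 25 tert-butyl(dimethyl)(non-1-yn-3-yloxy)silane (racemic)
Conditions: t-BuMe2SiCl, imidazole, DMF, rt
Reagents that add atoms: tert-butyldimethylsilyl chloride, CC(C)(C)[Si](C)(C)Cl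
Why: Standard silylation of a secondary alcohol.

Step 16
Reactants: 25 (silyl ether)
Product: 26 4-{[tert-butyl(dimethyl)silyl]oxy}dec-2-ynoic acid (racemic)
Conditions: n-BuLi, THF, −78 °C; CO2; cold 1 M HCl
Reagents that add atoms: carbon dioxide, O=C=O
Why: Deprotonation of the terminal alkyne and carboxylation of the lithium acetylide.

Step 17
Reactants: 21 (core alcohol); 26 (ynoic acid)
Product: 27 (3R,4S,4aS,6S,7R,8R,8aS)-4-(acetyloxy)-3,4a,6,8-tetramethyl-2-oxooctahydropyrano[3,2-b]pyran-7-yl 4-{[tert-butyl(dimethyl)silyl]oxy}dec-2-ynoate (C4′ epimers)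
Conditions: DCC, DMAP (10 mol %), CH2Cl2, 0 °C
Reagents that add atoms: none
Why: Steglich esterification of the C7 hydroxyl, with catalytic DMAP at 0 °C to keep the base-sensitive C2 centre intact.

Step 18
Reactants: 27 (silyl ether ester)
Product: 28 (3R,4S,4aS,6S,7R,8R,8aS)-4-(acetyloxy)-3,4a,6,8-tetramethyl-2-oxooctahydropyrano[3,2-b]pyran-7-yl 4-hydroxydec-2-ynoate (C4′ epimers)
Conditions: HF·pyridine, pyridine, THF, 0 °C
Reagents that add atoms: none
Why: Buffered fluoride cleaves the propargylic silyl ether, and a 4-hydroxy-2-ynoate cannot lactonize because the alkyne is linear.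

Step 19
Reactants: 28 (propargylic alcohol)
Product: 29 (3R,4S,4aS,6S,7R,8R,8aS)-4-(acetyloxy)-3,4a,6,8-tetramethyl-2-oxooctahydropyrano[3,2-b]pyran-7-yl 4-oxodec-2-ynoate
Conditions: Dess–Martin periodinane, NaHCO3, CH2Cl2, 0 °C
Reagents that add atoms: none
Why: Buffered Dess–Martin oxidation of the propargylic alcohol gives the ynone and removes the only undefined stereocentre.

Step 20
Reactants: 29 (ynone ester)
Product: 30 Botcinin J, (3R,4S,4aS,6S,7R,8R,8aS)-4-(acetyloxy)-3,4a,6,8-tetramethyl-2-oxooctahydropyrano[3,2-b]pyran-7-yl (2Z)-4-oxodec-2-enoate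
Conditions: H2 (1 atm), Pd on CaCO3 poisoned with Pb(OAc)2, quinoline, EtOAc, 0 °C, dark
Reagents that add atoms: none
Why: Syn semi-hydrogenation of the alkyne on the poisoned catalyst should give the Z-enone ester, with the reaction stopped at one equivalent of H2 and kept cold and dark to limit over-reduction and Z-to-E isomerization.

**Compound list**

1 | (4R)-4-benzyl-3-propanoyl-1,3-oxazolidin-2-one | CCC(=O)N1[C@H](Cc2ccccc2)COC1=O | starting material
2 | methacrolein | CC(=C)C=O | starting material
3 | (4R)-4-benzyl-3-[(2R,3R)-3-hydroxy-2,4-dimethylpent-4-enoyl]-1,3-oxazolidin-2-one | C=C(C)[C@H](O)[C@@H](C)C(=O)N1[C@H](Cc2ccccc2)COC1=O | intermediate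
4 | (2R,3R)-3-hydroxy-N-methoxy-N,2,4-trimethylpent-4-enamide | C=C(C)[C@H](O)[C@@H](C)C(=O)N(C)OC | intermediate
5 | (2R,3R)-3-(benzyloxy)-N-methoxy-N,2,4-trimethylpent-4-enamide | C=C(C)[C@H](OCc1ccccc1)[C@@H](C)C(=O)N(C)OC | intermediate
6 | isopropenylmagnesium bromide | CC(=C)[Mg]Br | starting material
7 | (4R,5R)-5-(benzyloxy)-2,4,6-trimethylhepta-1,6-dien-3-one | C=C(C)[C@H](OCc1ccccc1)[C@@H](C)C(=O)C(C)=C | intermediate
8 | (3S,4S,5R)-5-(benzyloxy)-2,4,6-trimethylhepta-1,6-dien-3-ol | C=C(C)[C@H](OCc1ccccc1)[C@@H](C)[C@H](O)C(C)=C | intermediate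
9 | (3S,4S,5R)-5-(benzyloxy)-3-hydroxy-4-methylheptane-2,6-dione | CC(=O)[C@H](OCc1ccccc1)[C@@H](C)[C@H](O)C(C)=O | intermediate
10 | 3-(trimethylsilyl)propanoic acid | C[Si](C)(C)CCC(=O)O | starting material
11 | prop-2-en-1-yl 3-(trimethylsilyl)propanoate | C[Si](C)(C)CCC(=O)OCC=C | intermediate
12 | prop-2-en-1-yl 2-formyl-3-(trimethylsilyl)propanoate (racemic, mainly enol) | C[Si](C)(C)CC(C=O)C(=O)OCC=C | intermediate
13 | prop-2-en-1-yl (2Z)-3-(acetyloxy)-2-[(trimethylsilyl)methyl]prop-2-enoate | C[Si](C)(C)C/C(C(=O)OCC=C)=C\OC(C)=O | intermediate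
14 | (2Z)-3-(acetyloxy)-2-[(trimethylsilyl)methyl]prop-2-enoic acid | C[Si](C)(C)C/C(C(=O)O)=C\OC(C)=O | intermediate
15 | 3-(acetyloxy)-2-[(trimethylsilyl)methyl]prop-2-enoyl chloride, same alkene geometry as 14 (2E by the sequence rule) | C[Si](C)(C)C/C(C(Cl)=O)=C\OC(C)=O | intermediate
16 | (3S,4R,5R)-5-(benzyloxy)-4-methyl-2,6-dioxoheptan-3-yl (2Z)-3-(acetyloxy)-2-[(trimethylsilyl)methyl]prop-2-enoate | CC(=O)[C@H](OCc1ccccc1)[C@@H](C)[C@H](OC(=O)/C(C[Si](C)(C)C)=C/OC(C)=O)C(C)=O | intermediate
17 | monocyclic 2-methylene δ-lactone with C3 acetate, C4 methyl and C4 trimethylsilyl ether, C5 side chain still carrying the C7 benzyl ether and the open C8 methyl ketone | CC(=O)[C@H](OCc1ccccc1)[C@@H](C)[C@@H]1OC(=O)C(=C)[C@H](OC(C)=O)[C@@]1(C)O[Si](C)(C)C | intermediate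
18 | bicyclic lactone as 19 but with a trimethylsilyloxy group on C8 (mixed silyl ketal, either C8 epimer) | c3ccccc3CO[C@@H]1[C@@H](C)[C@@H]2OC(=O)C(=C)[C@H](OC(C)=O)[C@@]2(C)OC1(C)O[Si](C)(C)C | intermediate
19 | (4S,4aS,6S,7R,8R,8aS)-7-(benzyloxy)-4a,6,8-trimethyl-3-methylidene-2-oxooctahydropyrano[3,2-b]pyran-4-yl acetate | c3ccccc3CO[C@@H]1[C@@H](C)[C@@H]2OC(=O)C(=C)[C@H](OC(C)=O)[C@@]2(C)O[C@H]1C | intermediate
20 | (3R,4S,4aS,6S,7R,8R,8aS)-7-(benzyloxy)-3,4a,6,8-tetramethyl-2-oxooctahydropyrano[3,2-b]pyran-4-yl acetate | c3ccccc3CO[C@@H]1[C@@H](C)[C@@H]2OC(=O)[C@H](C)[C@H](OC(C)=O)[C@@]2(C)O[C@H]1C | intermediate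
21 | (3R,4S,4aS,6S,7R,8R,8aS)-7-hydroxy-3,4a,6,8-tetramethyl-2-oxooctahydropyrano[3,2-b]pyran-4-yl acetate | O[C@@H]1[C@@H](C)[C@@H]2OC(=O)[C@H](C)[C@H](OC(C)=O)[C@@]2(C)O[C@H]1C | intermediate
22 | heptanal | CCCCCCC=O | starting material
23 | ethynylmagnesium bromide | C#C[Mg]Br | starting material
24 | non-1-yn-3-ol (racemic) | CCCCCCC(O)C#C | intermediate
25 | tert-butyl(dimethyl)(non-1-yn-3-yloxy)silane (racemic) | CCCCCCC(O[Si](C)(C)C(C)(C)C)C#C | intermediate
26 | 4-{[tert-butyl(dimethyl)silyl]oxy}dec-2-ynoic acid (racemic) | CCCCCCC(O[Si](C)(C)C(C)(C)C)C#CC(=O)O | intermediate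
27 | core 7-yl 4-{[tert-butyl(dimethyl)silyl]oxy}dec-2-ynoate (C4′ epimers; core as in 21) | CCCCCCC(O[Si](C)(C)C(C)(C)C)C#CC(=O)O[C@@H]1[C@@H](C)[C@@H]2OC(=O)[C@H](C)[C@H](OC(C)=O)[C@@]2(C)O[C@H]1C | intermediate
28 | core 7-yl 4-hydroxydec-2-ynoate (C4′ epimers) | CCCCCCC(O)C#CC(=O)O[C@@H]1[C@@H](C)[C@@H]2OC(=O)[C@H](C)[C@H](OC(C)=O)[C@@]2(C)O[C@H]1C | intermediate
29 | core 7-yl 4-oxodec-2-ynoate | CCCCCCC(=O)C#CC(=O)O[C@@H]1[C@@H](C)[C@@H]2OC(=O)[C@H](C)[C@H](OC(C)=O)[C@@]2(C)O[C@H]1C | intermediate
30 | Botcinin J | CCCCCCC(=O)/C=C\C(=O)O[C@@H]1[C@@H](C)[C@@H]2OC(=O)[C@H](C)[C@H](OC(C)=O)[C@@]2(C)O[C@H]1C | target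

**Step count and risks**

Total step count: 20. Longest linear sequence: 13 steps (1–6, 11–13, 17–20).

Steps most likely to fail:

1. Step 12. The doubly deactivated allylsilane may not add to the silyl-activated ketone before protodesilylation, may bond through C2, or may add with the wrong facial sense at C4. Fallback (known reactions; the same bond is made by a Mukaiyama aldol addition): it sets out from 9 and comes back at 21. Esterification of 9 with bromopyruvic acid (DCC) gives the bromopyruvate ester F1, and CsOAc replaces the bromide to give the acetoxypyruvate ester F2. Soft enolization of the pyruvate (Me3SiCl, Et3N), then Me3SiOTf and Et3SiH, bring about an intramolecular Mukaiyama aldol addition of C3 to the C4 ketone and the same reductive etherification, giving the bicyclic α-keto lactone F3. Tf2O with 2,6-lutidine gives the enol triflate F4, and Stille methylation (Pd(PPh3)4, Me4Sn, LiCl) gives the 3-methyl enol acetate lactone F5. Hydrogenation from the face opposite the C4 methyl (H2, Rh on Al2O3, then Pd on carbon) should set C2 and C3 together and remove the benzyl group, giving 21.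

2. Step 20. Over-reduction of the very electron-poor alkyne to the saturated keto ester, or Z-to-E isomerization on the catalyst. Fallback: it sets out from 21 and 26 and comes back at 30, with the Z geometry fixed on the robust silyl ether and the enone formed last by oxidation. Semi-hydrogenation of 26 over the same poisoned Pd catalyst gives the Z-silyloxy acid F6; esterification with 21 (DCC, DMAP) gives the Z-silyloxy ester F7; HF·pyridine at 0 °C gives the Z-hydroxy enoate F8, which is oxidized at once with Dess–Martin periodinane to 30.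

3. Step 11. Acetyl transfer from the activated enol acetate to the alcohol, loss of the Z geometry in the acid chloride, or acylation at the hemiketal oxygen of 9. Fallback: it sets out from 8 and 10 and comes back at 16, building the nucleophile on the substrate and unveiling the ketones last. Steglich esterification of 8 with 10 gives the silylpropanoate ester F9; formylation (LiN(i-Pr)2, HCO2Et, −78 °C) gives the formyl ester F10; Ac2O, Et3N and DMAP give the Z-enol acetate diene F11; Lemieux–Johnson cleavage (OsO4 cat., NaIO4, 2,6-lutidine) of the two electron-richer isopropenyl groups gives 16.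

**Further compounds**

F1 | step 12 | (3S,4R,5R)-5-(benzyloxy)-4-methyl-2,6-dioxoheptan-3-yl 3-bromo-2-oxopropanoate | CC(=O)[C@H](OCc1ccccc1)[C@@H](C)[C@H](OC(=O)C(=O)CBr)C(C)=O
F2 | step 12 | (3S,4R,5R)-5-(benzyloxy)-4-methyl-2,6-dioxoheptan-3-yl 3-(acetyloxy)-2-oxopropanoate | CC(=O)[C@H](OCc1ccccc1)[C@@H](C)[C@H](OC(=O)C(=O)COC(C)=O)C(C)=O
F3 | step 12 | (4aS,6S,7R,8R,8aS)-7-(benzyloxy)-4a,6,8-trimethyl-2,3-dioxooctahydropyrano[3,2-b]pyran-4-yl acetate (C4 epimers and enol) | c3ccccc3CO[C@@H]1[C@@H](C)[C@@H]2OC(=O)C(=O)C(OC(C)=O)[C@@]2(C)O[C@H]1C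
F4 | step 12 | enol triflate of F3 (C3=C4 double bond, 3-trifluoromethanesulfonyloxy, 4-acetoxy) | c3ccccc3CO[C@@H]1[C@@H](C)[C@@H]2OC(=O)C(OS(=O)(=O)C(F)(F)F)=C(OC(C)=O)[C@@]2(C)O[C@H]1C
F5 | step 12 | (4aS,6S,7R,8R,8aS)-7-(benzyloxy)-3,4a,6,8-tetramethyl-2-oxo-4a,7,8,8a-tetrahydro-2H,6H-pyrano[3,2-b]pyran-4-yl acetate | c3ccccc3CO[C@@H]1[C@@H](C)[C@@H]2OC(=O)C(C)=C(OC(C)=O)[C@@]2(C)O[C@H]1C
F6 | step 20 | (2Z)-4-{[tert-butyl(dimethyl)silyl]oxy}dec-2-enoic acid (racemic) | CCCCCCC(O[Si](C)(C)C(C)(C)C)/C=C\C(=O)O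
F7 | step 20 | core 7-yl (2Z)-4-{[tert-butyl(dimethyl)silyl]oxy}dec-2-enoate (C4′ epimers; core as in 21) | CCCCCCC(O[Si](C)(C)C(C)(C)C)/C=C\C(=O)O[C@@H]1[C@@H](C)[C@@H]2OC(=O)[C@H](C)[C@H](OC(C)=O)[C@@]2(C)O[C@H]1C
F8 | step 20 | core 7-yl (2Z)-4-hydroxydec-2-enoate (C4′ epimers) | CCCCCCC(O)/C=C\C(=O)O[C@@H]1[C@@H](C)[C@@H]2OC(=O)[C@H](C)[C@H](OC(C)=O)[C@@]2(C)O[C@H]1C
F9 | step 11 | (3S,4R,5R)-5-(benzyloxy)-2,4,6-trimethylhepta-1,6-dien-3-yl 3-(trimethylsilyl)propanoate | C=C(C)[C@H](OCc1ccccc1)[C@@H](C)[C@H](OC(=O)CC[Si](C)(C)C)C(C)=C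
F10 | step 11 | (3S,4R,5R)-5-(benzyloxy)-2,4,6-trimethylhepta-1,6-dien-3-yl 2-formyl-3-(trimethylsilyl)propanoate (mainly enol) | C=C(C)[C@H](OCc1ccccc1)[C@@H](C)[C@H](OC(=O)C(C=O)C[Si](C)(C)C)C(C)=C
F11 | step 11 | (3S,4R,5R)-5-(benzyloxy)-2,4,6-trimethylhepta-1,6-dien-3-yl (2Z)-3-(acetyloxy)-2-[(trimethylsilyl)methyl]prop-2-enoate | C=C(C)[C@H](OCc1ccccc1)[C@@H](C)[C@H](OC(=O)/C(C[Si](C)(C)C)=C/OC(C)=O)C(C)=C
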